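## Retrosynthetic overview

1. Target 16 ⇐ tribenzyl ether 15 by global hydrogenolysis, kept last so that the free ortho-hydroxybenzylamine and the 5-hydroxyflavanone never see base or heat.
2. 15 ⇐ chromone 13 + arylboronic acid 14: the C2–aryl bond and the (2S) centre come from a rhodium-catalysed asymmetric 1,4-arylation, not from a chalcone cyclisation; ring B is attached last.
3. 13 ⇐ N-methylpyridinium salt 10: the (R)-N-methylpiperidine (ring D) comes from an iridium-catalysed asymmetric hydrogenation of the aromatic pyridinium, not from a Mannich reaction with a piperideine.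
4. 10 ⇐ 6-iodochromone 6 + 2-pyridylzinc bromide 7 (Negishi), then MeI; the C6 regiochemistry comes from iodination ortho to the free 5-OH of 3.
5. Ring order: rings A and C are bought together as 5,7-dihydroxychromone 1; the pyridine ring is coupled on and then reduced to ring D; ring B comes in last.

Assumption: the absolute sense of induction of the chiral catalyst of step 7 is assigned by analogy with simpler substrates and is verified on first use by chiral HPLC and X-ray crystallography; should the sense prove reversed, the mirror-image ligand is used with no other change. In step 6 the ligand enantiomer is chosen to deliver (R)-13, and the sense of induction is verified in the same way.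

## Route

Step 1
Reactants: 1 5,7-dihydroxy-4H-chromen-4-one; 2 benzyl bromide
Product: 3 7-(benzyloxy)-5-hydroxy-4H-chromen-4-one
Conditions: K2CO3 (1.1 equiv), BnBr (1.05 equiv), acetone, reflux
Reagents that add atoms: benzyl bromide, BrCc1ccccc1
Why: Williamson ether synthesis; the 7-OH is the acidic, free phenol whereas the 5-OH is locked in a hydrogen bond to the C4 carbonyl, so one equivalent of BnBr with a weak base alkylates O7 only.

Step 2
Reactants: 3 7-(benzyloxy)-5-hydroxy-4H-chromen-4-one; 4 benzyltrimethylammonium dichloroiodate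
Product: 5 7-(benzyloxy)-5-hydroxy-6-iodo-4H-chromen-4-one
Conditions: BnMe3N·ICl2 (1.05 equiv), CaCO3, CH2Cl2–MeOH 5:2, rt
Reagents that add atoms: benzyltrimethylammonium dichloroiodate, C[N+](C)(C)Cc1ccccc1.Cl[I-]Cl
Why: Electrophilic aromatic iodination directed ortho to the free, chelated 5-OH, the known site of iodination of 5-hydroxy-7-alkoxy-chromones and -flavones; CaCO3 buffers the HCl, and the C6 position is confirmed by HMBC from the chelated OH proton.

Step 3
Reactants: 5 7-(benzyloxy)-5-hydroxy-6-iodo-4H-chromen-4-one; 2 benzyl bromide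
Product: 6 5,7-bis(benzyloxy)-6-iodo-4H-chromen-4-one
Conditions: K2CO3 (2 equiv), BnBr (1.5 equiv), DMF, 60 °C
Reagents that add atoms: benzyl bromide, BrCc1ccccc1
Why: Williamson etherification of the hindered chelated phenol under more forcing conditions; it caps the last phenol so that no ortho-hydroxybenzylamine (prone to quinone-methide epimerisation) exists before the final step.

Step 4
Reactants: 6 5,7-bis(benzyloxy)-6-iodo-4H-chromen-4-one; 7 2-pyridylzinc bromide
Product: 8 5,7-bis(benzyloxy)-6-(pyridin-2-yl)-4H-chromen-4-one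
Conditions: 7 (0.5 M in THF, 1.8 equiv), Pd2(dba)3 (2.5 mol %), XPhos (10 mol %), THF, 65 °C
Reagents that add atoms: 2-pyridylzinc bromide, Br[Zn]c1ccccn1
Why: Negishi cross-coupling; zerovalent palladium carrying the bulky biarylphosphine inserts into the di-ortho-substituted C–I bond, the 2-pyridylzinc reagent avoids the protodeboronation of 2-pyridylboron reagents, and the chromone is inert to organozinc halides.

Step 5
Reactants: 8 5,7-bis(benzyloxy)-6-(pyridin-2-yl)-4H-chromen-4-one; 9 iodomethane
Product: 10 2-[5,7-bis(benzyloxy)-4-oxo-4H-chromen-6-yl]-1-methylpyridin-1-ium iodide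
Conditions: MeI (10 equiv), MeCN, 80 °C, sealed tube
Reagents that add atoms: iodomethane, CI
Why: Menshutkin N-alkylation; the pyridine nitrogen is the only site nucleophilic enough for MeI (the chromone carbonyl and the benzyl ethers are not), and every atom of both reactants ends in the salt.

Step 6
Reactants: 10 2-[5,7-bis(benzyloxy)-4-oxo-4H-chromen-6-yl]-1-methylpyridin-1-ium iodide
Product: 13 5,7-bis(benzyloxy)-6-[(2R)-1-methylpiperidin-2-yl]-4H-chromen-4-one, via cyclic iminium iodide 11 (not isolated), via piperidinium iodide 12 (not isolated)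
Conditions: H2 (50 bar), [Ir(cod)Cl]2 (2 mol %), SEGPHOS (4.4 mol %, the one enantiomer that furnishes 13), CH2Cl2–toluene 1:1, 30 °C; then aq. NaHCO3
Reagents that add atoms: none
Why: Proposed new method: asymmetric hydrogenation of a pyridinium salt, in which the iridium hydride/diphosphine/iodide catalyst reduces the activated pyridinium stepwise (1,4-hydride addition, enamine protonation by the HI formed, second hydride) to iminium 11, and the chiral trivalent iridium hydride then adds to one face of its C=N+ bond to set the (R) centre and give salt 12, whose protonated nitrogen cannot bind the catalyst, while the neutral chromone C2=C3 bond is a far weaker hydride acceptor and is left alone; the closest known reaction type is the iridium-catalysed asymmetric hydrogenation of N-benzyl-2-arylpyridinium halides, not yet shown for an N-methyl salt bearing a 2,6-dialkoxyaryl group.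

Step 7
Reactants: 13 5,7-bis(benzyloxy)-6-[(2R)-1-methylpiperidin-2-yl]-4H-chromen-4-one; 14 4-(benzyloxy)phenylboronic acid
Product: 15 (2S)-5,7-bis(benzyloxy)-2-[4-(benzyloxy)phenyl]-6-[(2R)-1-methylpiperidin-2-yl]chroman-4-one
Conditions: 14 (3 equiv), [Rh(OH)(cod)]2 (2.5 mol %), (S)-MeO-F12-BIPHEP [(S)-2,2'-bis[bis(3,4,5-trifluorophenyl)phosphino]-6,6'-dimethoxy-1,1'-biphenyl] (5.5 mol %), toluene–H2O 10:1, 40 °C, no added base
Reagents that add atoms: 4-(benzyloxy)phenylboronic acid, OB(O)c1ccc(OCc2ccccc2)cc1
Why: Hayashi–Miyaura asymmetric 1,4-addition to a chromone; the aryl group on monovalent rhodium bound to the electron-poor chiral diphosphine inserts into one face of the C2=C3 bond under catalyst control to set (2S) (the remote piperidine centre has no say), water protonates C3, and the base-free medium suppresses retro-oxa-Michael opening of the flavanone.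

Step 8
Reactants: 15 (2S)-5,7-bis(benzyloxy)-2-[4-(benzyloxy)phenyl]-6-[(2R)-1-methylpiperidin-2-yl]chroman-4-one
Product: 16 (2S)-5,7-dihydroxy-2-(4-hydroxyphenyl)-6-[(2R)-1-methylpiperidin-2-yl]chroman-4-one (CNP0146489.2)
Conditions: H2 (1 atm), Pd/C (10 wt %), EtOAc–MeOH 1:1, rt, stopped after uptake of 3 equiv; filtration and concentration below 30 °C
Reagents that add atoms: none
Why: Catalytic hydrogenolysis of three aryl benzyl ethers under neutral conditions at room temperature, which touches neither stereocentre; the hindered ring benzylic C–N bond, the C2–O bond and the chelated ketone are much slower to reduce, so the reaction is stopped at three equivalents of H2.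

## Compound list

1 | 5,7-dihydroxy-4H-chromen-4-one | O=c1ccoc2cc(O)cc(O)c12 | starting material
2 | benzyl bromide | BrCc1ccccc1 | starting material
3 | 7-(benzyloxy)-5-hydroxy-4H-chromen-4-one | O=c1ccoc2cc(OCc3ccccc3)cc(O)c12 | intermediate
4 | benzyltrimethylammonium dichloroiodate | C[N+](C)(C)Cc1ccccc1.Cl[I-]Cl | starting material
5 | 7-(benzyloxy)-5-hydroxy-6-iodo-4H-chromen-4-one | O=c1ccoc2cc(OCc3ccccc3)c(I)c(O)c12 | intermediate
6 | 5,7-bis(benzyloxy)-6-iodo-4H-chromen-4-one | O=c1ccoc2cc(OCc3ccccc3)c(I)c(OCc3ccccc3)c12 | intermediate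
7 | 2-pyridylzinc bromide, bromo(pyridin-2-yl)zinc | Br[Zn]c1ccccn1 | starting material
8 | 5,7-bis(benzyloxy)-6-(pyridin-2-yl)-4H-chromen-4-one | O=c1ccoc2cc(OCc3ccccc3)c(-c3ccccn3)c(OCc3ccccc3)c12 | intermediate
9 | iodomethane | CI | starting material
10 | 2-[5,7-bis(benzyloxy)-4-oxo-4H-chromen-6-yl]-1-methylpyridin-1-ium iodide | C[n+]1ccccc1-c1c(OCc2ccccc2)cc2occc(=O)c2c1OCc1ccccc1.[I-] | intermediate
11 | 6-[5,7-bis(benzyloxy)-4-oxo-4H-chromen-6-yl]-1-methyl-2,3,4,5-tetrahydropyridin-1-ium iodide, the cyclic iminium formed in the flask in step 6 | C[N+]1=C(CCCC1)c1c(OCc2ccccc2)cc2occc(=O)c2c1OCc1ccccc1.[I-] | intermediate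
12 | (2R)-2-[5,7-bis(benzyloxy)-4-oxo-4H-chromen-6-yl]-1-methylpiperidin-1-ium iodide, the hydroiodide formed in the flask in step 6 | C[NH+]1CCCC[C@@H]1c1c(OCc2ccccc2)cc2occc(=O)c2c1OCc1ccccc1.[I-] | intermediate
13 | 5,7-bis(benzyloxy)-6-[(2R)-1-methylpiperidin-2-yl]-4H-chromen-4-one | CN1CCCC[C@@H]1c1c(OCc2ccccc2)cc2occc(=O)c2c1OCc1ccccc1 | intermediate
14 | 4-(benzyloxy)phenylboronic acid | OB(O)c1ccc(OCc2ccccc2)cc1 | starting material
15 | (2S)-5,7-bis(benzyloxy)-2-[4-(benzyloxy)phenyl]-6-[(2R)-1-methylpiperidin-2-yl]chroman-4-one | CN1CCCC[C@@H]1c1c(OCc2ccccc2)cc2c(c1OCc1ccccc1)C(=O)C[C@@H](c1ccc(OCc3ccccc3)cc1)O2 | intermediate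
16 | (2S)-5,7-dihydroxy-2-(4-hydroxyphenyl)-6-[(2R)-1-methylpiperidin-2-yl]chroman-4-one | CN1CCCC[C@@H]1c1c(O)cc2c(c1O)C(=O)C[C@@H](c1ccc(O)cc1)O2 | target

## Step count and risk

Total steps: 8. Longest linear sequence: 8 steps, from 1 to 16; all other partners (2, 4, 7, 9, 14) are bought.

The three steps most likely to fail are steps 6, 7 and 4.

Step 6 (asymmetric hydrogenation of the N-methylpyridinium) is the least precedented step. The ee on a di-ortho-substituted N-methyl substrate is unknown, and the chromone double bond must survive. The fallback sets out from 10 and gives up catalyst control in favour of classical resolution. Hydrogenation of 10 with the non-selective catalyst made from [Ir(cod)Cl]2 and racemic SEGPHOS passes through 11 and gives 12 together with its mirror image, (2S)-2-[5,7-bis(benzyloxy)-4-oxo-4H-chromen-6-yl]-1-methylpiperidin-1-ium iodide F2. After aqueous NaHCO3 this becomes a 1:1 mixture of 13 and its enantiomer 5,7-bis(benzyloxy)-6-[(2S)-1-methylpiperidin-2-yl]-4H-chromen-4-one F3. The mixture is resolved by crystallisation from EtOH with a tartaric acid derivative chosen by a small screen, written here for di-O-p-toluoyltartaric acid of the required handedness. This gives the 1:1 salt of 13 with di-O-p-toluoyltartaric acid F4, while F3 stays in the mother liquor. Aqueous NaHCO3 frees the amine and the route is rejoined at 13.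

Step 7 (asymmetric 1,4-arylation) may be slow on this electron-rich, 5-alkoxy-substituted chromone, and the basic amine could promote ring opening of the product and erode the C2 configuration. The fallback sets out from 13 and builds ring C the classical way, relying on diastereomer separation. Aqueous KOH in EtOH at 60 °C opens the pyranone and expels C2 as formate (retro-Claisen) to give 1-{2,4-bis(benzyloxy)-6-hydroxy-3-[(2R)-1-methylpiperidin-2-yl]phenyl}ethan-1-one F5. Claisen–Schmidt condensation with commercial 4-(benzyloxy)benzaldehyde (KOH, EtOH, rt) gives (E)-1-{2,4-bis(benzyloxy)-6-hydroxy-3-[(2R)-1-methylpiperidin-2-yl]phenyl}-3-[4-(benzyloxy)phenyl]prop-2-en-1-one F6. NaOAc in refluxing EtOH closes the ring by oxa-Michael addition to a mixture of 15 and its C2 epimer (2R)-5,7-bis(benzyloxy)-2-[4-(benzyloxy)phenyl]-6-[(2R)-1-methylpiperidin-2-yl]chroman-4-one F7. The two are diastereomers and are separated by preparative HPLC; F7 is returned to the same NaOAc conditions to re-equilibrate. The route is rejoined at 15.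

Step 4 (Negishi coupling) joins a pyridyl group to an iodide flanked by two benzyloxy groups, and may stall at oxidative addition or lose the pyridylzinc reagent to homocoupling. The fallback sets out from 6 and reverses the polarity of the coupling. Zn dust activated with LiCl (THF, 50 °C) inserts into the C–I bond, with the chromone and benzyl ethers tolerated, to give [5,7-bis(benzyloxy)-4-oxo-4H-chromen-6-yl]zinc iodide F1. F1 is coupled with commercial 2-bromopyridine under Pd(OAc)2 (3 mol %) and SPhos (6 mol %) in THF at 60 °C, so that oxidative addition now takes place at the unhindered partner. The route is rejoined at 8.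

## Further compounds

F1 | step 4 | [5,7-bis(benzyloxy)-4-oxo-4H-chromen-6-yl]zinc iodide | I[Zn]c1c(OCc2ccccc2)cc2occc(=O)c2c1OCc1ccccc1
F2 | step 6 | (2S)-2-[5,7-bis(benzyloxy)-4-oxo-4H-chromen-6-yl]-1-methylpiperidin-1-ium iodide | C[NH+]1CCCC[C@H]1c1c(OCc2ccccc2)cc2occc(=O)c2c1OCc1ccccc1.[I-]
F3 | step 6 | 5,7-bis(benzyloxy)-6-[(2S)-1-methylpiperidin-2-yl]-4H-chromen-4-one | CN1CCCC[C@H]1c1c(OCc2ccccc2)cc2occc(=O)c2c1OCc1ccccc1
F4 | step 6 | 1:1 salt of 13 with di-O-p-toluoyltartaric acid (one enantiomer; the structure does not show the hand of the acid) | C[NH+]1CCCC[C@@H]1c1c(OCc2ccccc2)cc2occc(=O)c2c1OCc1ccccc1.Cc1ccc(cc1)C(=O)OC(C([O-])=O)C(OC(=O)c1ccc(C)cc1)C(O)=O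
F5 | step 7 | 1-{2,4-bis(benzyloxy)-6-hydroxy-3-[(2R)-1-methylpiperidin-2-yl]phenyl}ethan-1-one | CN1CCCC[C@@H]1c1c(OCc2ccccc2)cc(O)c(C(C)=O)c1OCc1ccccc1
F6 | step 7 | (E)-1-{2,4-bis(benzyloxy)-6-hydroxy-3-[(2R)-1-methylpiperidin-2-yl]phenyl}-3-[4-(benzyloxy)phenyl]prop-2-en-1-one | CN1CCCC[C@@H]1c1c(OCc2ccccc2)cc(O)c(C(=O)/C=C/c2ccc(OCc3ccccc3)cc2)c1OCc1ccccc1
F7 | step 7 | (2R)-5,7-bis(benzyloxy)-2-[4-(benzyloxy)phenyl]-6-[(2R)-1-methylpiperidin-2-yl]chroman-4-one | CN1CCCC[C@@H]1c1c(OCc2ccccc2)cc2c(c1OCc1ccccc1)C(=O)C[C@H](c1ccc(OCc3ccccc3)cc1)O2
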